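## Retrosynthetic overview

1. Cyclohexene locants: C1 bears the 4-methylpent-3-enyl chain, C2 is =CH, C3 bears flavanone C6, C4 the aroyl group, C5 the 2,4-dihydroxyphenyl ring, C6 is CH2. The feature used: C3 is both allylic to C1=C2 and benzylic to A-ring C6 (flanked by O5 and O7), C4 is α to the aroyl C=O, and all three ring substituents are equatorial (3,4-trans, 4,5-trans).
2. Key cut, with no cycloaddition: the C3–C4 bond is formed when an acyclic tertiary styryl carbinol ionises to a vinylogous quinone-methide cation and a tethered β-keto ester enol captures it in a 6-endo mode. The random C1 carbinol centre is erased, and C5 alone relays C3 (then C4).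
3. The acyclic precursor comes from four pieces. A Heck reaction makes A-ring C6–C3, a vinyl Grignard addition makes C1–C2, an asymmetric Michael addition makes C4–C5 and sets C5, and a Claisen–Schmidt condensation with 6-methylhept-5-en-2-one makes C5–C6.
4. The base-labile flavanone C2 centre is made last. A catalyst-controlled Rh 1,4-addition of the B-ring boronic acid to a chromone carried through the route sets it.
5. Ring order: chromone pyranone (bought), then cyclohexene (step 13), then chromanone C-ring by saturation of the chromone (step 17).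

Key step: step 13

**Abbreviations:** MOM = CH2OCH3; TMSE = CH2CH2SiMe3; ArK = 2,4-bis(methoxymethoxy)-3-(3-methylbut-2-enyl)phenyl; ArR = 2,4-bis(methoxymethoxy)phenyl; Chr = 5,7-bis(methoxymethoxy)-4-oxo-4H-chromen-6-yl.

**Assumption:** One pseudoenantiomer of the cinchona amine (step 7) and one enantiomer of Ph-bod* (step 17) are taken to deliver the nucleophile to the Re face of the acceptor β-carbon; each is chosen by trial.

## Route

Step 1
Reactants: 1 2,4-dihydroxyacetophenone
Product: 2 1-[2,4-dihydroxy-3-(3-methylbut-2-enyl)phenyl]ethanone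
Conditions: prenyl bromide, KOH, MeOH/H2O, 0 °C → rt
Reagents that add atoms: prenyl bromide, CC(C)=CCBr
Why: C-alkylation of the ambident resorcinolate in protic medium should favour the doubly activated C3 between the two oxygens, with O- and C5-alkylated isomers removed by chromatography.

Step 2
Reactants: 2 1-[2,4-dihydroxy-3-(3-methylbut-2-enyl)phenyl]ethanone
Product: 3 1-ArK-ethanone
Conditions: NaH, MOMCl, DMF, 0 °C → rt
Reagents that add atoms: chloromethyl methyl ether, COCCl
Why: Williamson-type acetalisation with NaH also caps the chelated 2-OH, and MOM ethers tolerate every later basic and organometallic step.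

Step 3
Reactants: 3 1-ArK-ethanone
Product: 4 methyl 3-ArK-3-oxopropanoate
Conditions: NaH, (MeO)2CO, THF, reflux; cold dilute HCl quench
Reagents that add atoms: dimethyl carbonate, COC(=O)OC
Why: Claisen-type C-acylation of the methyl ketone enolate is driven by formation of the stabilised β-keto ester enolate.

Step 4
Reactants: 4 methyl 3-ArK-3-oxopropanoate
Product: 5 2-(trimethylsilyl)ethyl 3-ArK-3-oxopropanoate
Conditions: Me3SiCH2CH2OH, DMAP (cat.), toluene, reflux (–MeOH)
Reagents that add atoms: 2-(trimethylsilyl)ethanol, C[Si](C)(C)CCO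
Why: DMAP-catalysed transesterification of β-keto esters installs an ester that survives Pd(0) in step 12 and is removed by fluoride in step 14.

Step 5
Reactants: 6 2,4-dihydroxybenzaldehyde
Product: 7 2,4-bis(methoxymethoxy)benzaldehyde
Conditions: NaH, MOMCl, DMF, 0 °C → rt
Reagents that add atoms: chloromethyl methyl ether, COCCl
Why: This is a standard bis-acetalisation of both phenols.

Step 6
Reactants: 7 2,4-bis(methoxymethoxy)benzaldehyde; 8 6-methylhept-5-en-2-one
Product: 9 (E)-1-ArR-7-methylocta-1,6-dien-3-one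
Conditions: 8 (3 equiv), 10 % aq NaOH, EtOH, rt
Reagents that add atoms: none
Why: Base-mediated Claisen–Schmidt condensation of a methyl alkyl ketone with an aryl aldehyde takes place at the methyl group and gives the E-enone, forming C5–C6 and bringing in C1 with the whole side chain.

Step 7
Reactants: 5 2-(trimethylsilyl)ethyl 3-ArK-3-oxopropanoate; 9 (E)-1-ArR-7-methylocta-1,6-dien-3-one
Product: 10 2-(trimethylsilyl)ethyl (3S)-2-(ArK-carbonyl)-3-ArR-9-methyl-5-oxodec-8-enoate (C2 epimers)
Conditions: 9-amino-9-deoxy-epi-quinine or 9-amino-9-deoxy-epi-quinidine (20 mol %, the pseudoenantiomer that gives (3S)-10), CF3CO2H (40 mol %), toluene, rt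
Reagents that add atoms: none
Why: Asymmetric Michael addition of a 1,3-dicarbonyl compound to a β-aryl enone under primary-amine iminium catalysis forms C4–C5, and the shielded iminium ion directs Re-face attack to set C5 (S), while the labile C4 centre is irrelevant.

Step 8
Reactants: 10 Michael adduct
Product: 11 2-(trimethylsilyl)ethyl (3S)-2-(ArK-carbonyl)-3-ArR-5-ethenyl-5-hydroxy-9-methyldec-8-enoate (epimers at C2 and C5; may sit partly as its cyclic hemiketal)
Conditions: LaCl3·2LiCl, CH2=CHMgBr (2.3 equiv), THF, –78 → –20 °C; aq NH4Cl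
Reagents that add atoms: vinylmagnesium bromide, C=C[Mg]Br
Why: The first equivalent of Grignard reagent turns the β-keto ester into an inert enolate that masks the aryl ketone and ester, so the Grignard 1,2-addition occurs only at the dialkyl ketone, and the new carbinol centre need not be controlled because step 13 erases it.

Step 9
Reactants: 12 5,7-dihydroxy-4H-chromen-4-one
Product: 13 5-hydroxy-7-(methoxymethoxy)-4H-chromen-4-one
Conditions: MOMCl (1.1 equiv), K2CO3, acetone, rt
Reagents that add atoms: chloromethyl methyl ether, COCCl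
Why: The free, more acidic 7-OH is alkylated selectively while the 5-OH stays locked in its hydrogen bond to C4=O.

Step 10
Reactants: 13 5-hydroxy-7-(methoxymethoxy)-4H-chromen-4-one
Product: 14 5-hydroxy-6-iodo-7-(methoxymethoxy)-4H-chromen-4-one
Conditions: NIS, DMF, rt, dark
Reagents that add atoms: N-iodosuccinimide, O=C1CCC(=O)N1I
Why: Electrophilic aromatic iodination under neutral conditions should go ortho to the free chelated 5-OH (C6), the pattern known for 5-hydroxy-7-alkoxy chromones and flavones, which fixes the 6- rather than 8-linkage of the target.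

Step 11
Reactants: 14 5-hydroxy-6-iodo-7-(methoxymethoxy)-4H-chromen-4-one
Product: 15 6-iodo-5,7-bis(methoxymethoxy)-4H-chromen-4-one
Conditions: NaH, MOMCl, DMF, 0 °C → rt
Reagents that add atoms: chloromethyl methyl ether, COCCl
Why: Capping the 5-OH removes the only phenol that could trap the later cation as a 2H-chromene.

Step 12
Reactants: 11 vinyl carbinol; 15 6-iodo-5,7-bis(methoxymethoxy)-4H-chromen-4-one
Product: 16 2-(trimethylsilyl)ethyl (3S)-2-(ArK-carbonyl)-3-ArR-5-[(E)-2-Chr-ethenyl]-5-hydroxy-9-methyldec-8-enoate (epimers at C2 and C5)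
Conditions: Pd(OAc)2 (5 mol %), n-Bu4NCl, NaHCO3, DMF, 70 °C
Reagents that add atoms: none
Why: The Heck reaction of aryl iodides with tertiary vinyl carbinols gives E-styryl carbinols because no β-hydrogen sits on the carbinol carbon, the trisubstituted alkenes are inert, and the bicarbonate buffer protects the ionisable product.

Step 13
Reactants: 16 styryl carbinol β-keto ester
Product: 18 2-(trimethylsilyl)ethyl cyclohexenecarboxylate with C1 4-methylpent-3-enyl, C1=C2, C3 Chr, C4 quaternary (ArK-carbonyl and CO2TMSE, configuration inconsequential) and C5 ArR, the C3 and C5 aryl groups cis [CIP (3S,5R), the same spatial arrangement as 3R,5S in 20, because the quaternary C4 outranks the aryl groups], via allyl cation 17 (not isolated)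
Conditions: (PhO)2P(O)OH (10 mol %), CH2Cl2/(CF3)2CHOH 4:1, 4 Å MS, –20 °C → rt
Reagents that add atoms: none
Why: Proposed new method: the acid ionises the tertiary, styryl-conjugated C1–OH, so both carbinol epimers give the same planar cation 17 (a vinylogous quinone-methide cation with its charge on C3 and the O5/O7/O1-substituted A ring), and the tethered β-keto ester enol carbon C4 adds to C3, while any O-trapped material (the hemiketal-derived 3,4-dihydro-2H-pyran) re-ionises or shifts [3,3] to the same product, which makes C–C formation the sink. The closest known reaction types are the acid-catalysed dehydrative SN1′ allylic alkylation of 1,3-dicarbonyl compounds with aryl-conjugated allylic alcohols and the addition of β-keto esters to quinone methides made in situ; the new elements are the intramolecular 6-endo mode, the quaternary C4 and the 1,3-stereorelay. The cyclohexene closes by 6-endo attack on the C3 terminus of the C1–C2–C3 allyl cation (attack at C1 would give a cyclobutane), which places C1=C2 regiospecifically. C3 is controlled by C5: in the half-chair transition state the C5 aryl group is equatorial and the E-disposed A ring is pseudo-equatorial, giving the 3,5-cis relation, and reversible ionisation lets this diequatorial isomer accumulate; C4 is reset in step 14. The step needs the enol to outcompete the two trisubstituted side-chain alkenes and the ortho MOM oxygens, which is secured by the higher nucleophilicity of the enol, by the absence of any free phenol to trap a cyclised cation, and by the reversibility of alkene attack on so stabilised a cation.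

Step 14
Reactants: 18 cyclohexene β-keto ester
Product: 20 (3R,4R,5S)-all-trans ketone: ArK ketone at C4, Chr at C3, ArR at C5, 4-methylpent-3-enyl at C1 (C1=C2), via β-keto acid 19 (not isolated)
Conditions: TBAF, THF, 0 → 40 °C; then DBU (20 mol %), rt; aq NH4Cl
Reagents that add atoms: none
Why: Fluoride-induced fragmentation of the TMSE ester gives a β-keto acid that decarboxylates, and base equilibration of the α-centre sets C4 (R) under thermodynamic control because only the 3,4-trans-4,5-trans isomer has all three substituents equatorial.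

Step 15
Reactants: 21 4-bromoresorcinol
Product: 22 1-bromo-2,4-bis(methoxymethoxy)benzene
Conditions: NaH, MOMCl, DMF, 0 °C → rt
Reagents that add atoms: chloromethyl methyl ether, COCCl
Why: This is a standard bis-acetalisation of both phenols.

Step 16
Reactants: 22 1-bromo-2,4-bis(methoxymethoxy)benzene
Product: 24 2,4-bis(methoxymethoxy)phenylboronic acid, via aryllithium 23 (not isolated)
Conditions: n-BuLi, THF, –78 °C; B(Oi-Pr)3, –78 °C → rt; aq NH4Cl
Reagents that add atoms: n-butyllithium, [Li]CCCC (lithium of 23 only); triisopropyl borate, CC(C)OB(OC(C)C)OC(C)C; water, O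
Why: Bromine–lithium exchange is faster than ortho-deprotonation, and borylation followed by mild hydrolysis gives the boronic acid without loss of MOM groups.

Step 17
Reactants: 20 all-trans chromone ketone; 24 2,4-bis(methoxymethoxy)phenylboronic acid
Product: 25 octa-MOM ether of the target: (2S)-2-ArR-5,7-bis(methoxymethoxy)chroman-4-one bearing at C6 the (3R,4R,5S)-cyclohexenyl unit of 20
Conditions: [RhCl(C2H4)2]2 (2.5 mol %), Ph-bod* (5.5 mol %, ligand enantiomer chosen for the 2S configuration), K3PO4 (0.2 equiv), 24 (3 equiv), toluene/H2O 10:1, 40 °C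
Reagents that add atoms: none
Why: Rh/chiral-diene 1,4-addition of arylboronic acids to chromones (Hayashi–Miyaura type) gives flavanones, the ligand directs Re-face delivery at C2 to set 2S independently of the remote core, and the nearly neutral medium avoids retro-oxa-Michael opening.

Step 18
Reactants: 25 octa-MOM ether
Product: 27 target CNP0256494.1, (2S)-flavanone with (3R,4R,5S)-cyclohexene, via octakis(trimethylsilyl) ether 26 (not isolated)
Conditions: TMSOTf (24 equiv), 2,2′-bipyridyl (36 equiv), MeCN/CH2Cl2, 0 °C → rt; then H2O, rt; NaHCO3 work-up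
Reagents that add atoms: trimethylsilyl trifluoromethanesulfonate, C[Si](C)(C)OS(=O)(=O)C(F)(F)F (Me3Si groups of 26 only; none remain in 27)
Why: Silyl triflate/bipyridyl cleavage of aromatic MOM ethers runs through aryl silyl ethers in a buffered aprotic medium, so the phenols appear only on neutral hydrolysis and no acid is present to add them to C1=C2 or the prenyl alkene, or to ionise the flavanone C2–O1 bond.

## Compound list

1 | 2,4-dihydroxyacetophenone | CC(=O)c1ccc(O)cc1O | starting material
2 | 1-[2,4-dihydroxy-3-(3-methylbut-2-enyl)phenyl]ethanone | CC(=O)c1ccc(O)c(CC=C(C)C)c1O | intermediate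
3 | 1-[2,4-bis(methoxymethoxy)-3-(3-methylbut-2-enyl)phenyl]ethanone | CC(=O)c1ccc(OCOC)c(CC=C(C)C)c1OCOC | intermediate
4 | methyl 3-ArK-3-oxopropanoate | COC(=O)CC(=O)c1ccc(OCOC)c(CC=C(C)C)c1OCOC | intermediate
5 | 2-(trimethylsilyl)ethyl 3-ArK-3-oxopropanoate | C[Si](C)(C)CCOC(=O)CC(=O)c1ccc(OCOC)c(CC=C(C)C)c1OCOC | intermediate
6 | 2,4-dihydroxybenzaldehyde | O=Cc1ccc(O)cc1O | starting material
7 | 2,4-bis(methoxymethoxy)benzaldehyde | O=Cc1ccc(OCOC)cc1OCOC | intermediate
8 | 6-methylhept-5-en-2-one | CC(=O)CCC=C(C)C | starting material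
9 | (E)-1-ArR-7-methylocta-1,6-dien-3-one | CC(C)=CCCC(=O)/C=C/c1ccc(OCOC)cc1OCOC | intermediate
10 | (3S)-Michael adduct (C2 epimers) | C[Si](C)(C)CCOC(=O)C(C(=O)c1ccc(OCOC)c(CC=C(C)C)c1OCOC)[C@@H](c1ccc(OCOC)cc1OCOC)CC(=O)CCC=C(C)C | intermediate
11 | (3S)-tertiary vinyl carbinol (epimers at C2, C5) | C[Si](C)(C)CCOC(=O)C(C(=O)c1ccc(OCOC)c(CC=C(C)C)c1OCOC)[C@@H](c1ccc(OCOC)cc1OCOC)CC(O)(C=C)CCC=C(C)C | intermediate
12 | 5,7-dihydroxy-4H-chromen-4-one | O=c1ccoc2cc(O)cc(O)c12 | starting material
13 | 5-hydroxy-7-(methoxymethoxy)-4H-chromen-4-one | O=c1ccoc2cc(OCOC)cc(O)c12 | intermediate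
14 | 5-hydroxy-6-iodo-7-(methoxymethoxy)-4H-chromen-4-one | O=c1ccoc2cc(OCOC)c(I)c(O)c12 | intermediate
15 | 6-iodo-5,7-bis(methoxymethoxy)-4H-chromen-4-one | O=c1ccoc2cc(OCOC)c(I)c(OCOC)c12 | intermediate
16 | (3S)-(E)-styryl carbinol β-keto ester (epimers at C2, C5) | C[Si](C)(C)CCOC(=O)C(C(=O)c1ccc(OCOC)c(CC=C(C)C)c1OCOC)[C@@H](c1ccc(OCOC)cc1OCOC)CC(O)(/C=C/c1c(OCOC)cc2occc(=O)c2c1OCOC)CCC=C(C)C | intermediate
17 | allyl / vinylogous quinone-methide cation (not isolated) | C[Si](C)(C)CCOC(=O)C(C(=O)c1ccc(OCOC)c(CC=C(C)C)c1OCOC)[C@@H](c1ccc(OCOC)cc1OCOC)CC(CCC=C(C)C)=C[CH+]c1c(OCOC)cc2occc(=O)c2c1OCOC | intermediate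
18 | cyclohexene β-keto ester, 3,5-cis, C4 quaternary | CC(C)=CCCC1=C[C@@H](c2c(OCOC)cc3occc(=O)c3c2OCOC)C(C(=O)c2ccc(OCOC)c(CC=C(C)C)c2OCOC)(C(=O)OCC[Si](C)(C)C)[C@@H](c2ccc(OCOC)cc2OCOC)C1 | intermediate
19 | β-keto acid (not isolated) | CC(C)=CCCC1=C[C@@H](c2c(OCOC)cc3occc(=O)c3c2OCOC)C(C(=O)c2ccc(OCOC)c(CC=C(C)C)c2OCOC)(C(=O)O)[C@@H](c2ccc(OCOC)cc2OCOC)C1 | intermediate
20 | (3R,4R,5S)-all-trans chromone ketone | CC(C)=CCCC1=C[C@@H](c2c(OCOC)cc3occc(=O)c3c2OCOC)[C@H](C(=O)c2ccc(OCOC)c(CC=C(C)C)c2OCOC)[C@@H](c2ccc(OCOC)cc2OCOC)C1 | intermediate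
21 | 4-bromoresorcinol | Oc1ccc(Br)c(O)c1 | starting material
22 | 1-bromo-2,4-bis(methoxymethoxy)benzene | COCOc1ccc(Br)c(OCOC)c1 | intermediate
23 | 2,4-bis(methoxymethoxy)phenyllithium (not isolated) | [Li]c1ccc(OCOC)cc1OCOC | intermediate
24 | 2,4-bis(methoxymethoxy)phenylboronic acid | OB(O)c1ccc(OCOC)cc1OCOC | intermediate
25 | octa-MOM ether of the target, (2S; 3R,4R,5S) | CC(C)=CCCC1=C[C@@H](c2c(OCOC)cc3c(c2OCOC)C(=O)C[C@@H](c2ccc(OCOC)cc2OCOC)O3)[C@H](C(=O)c2ccc(OCOC)c(CC=C(C)C)c2OCOC)[C@@H](c2ccc(OCOC)cc2OCOC)C1 | intermediate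
26 | octakis(trimethylsilyl) ether of the target (not isolated) | CC(C)=CCCC1=C[C@@H](c2c(O[Si](C)(C)C)cc3c(c2O[Si](C)(C)C)C(=O)C[C@@H](c2ccc(O[Si](C)(C)C)cc2O[Si](C)(C)C)O3)[C@H](C(=O)c2ccc(O[Si](C)(C)C)c(CC=C(C)C)c2O[Si](C)(C)C)[C@@H](c2ccc(O[Si](C)(C)C)cc2O[Si](C)(C)C)C1 | intermediate
27 | CNP0256494.1 | CC(C)=CCCC1=C[C@@H](c2c(O)cc3c(c2O)C(=O)C[C@@H](c2ccc(O)cc2O)O3)[C@H](C(=O)c2ccc(O)c(CC=C(C)C)c2O)[C@@H](c2ccc(O)cc2O)C1 | target

## Step count and risks

Total step count: 18.
Longest linear sequence: 11 (steps 1, 2, 3, 4, 7, 8, 12, 13, 14, 17, 18).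

### Steps most likely to fail

**Step 13 (labelled step).**
- The cation may lose a proton to trienes that oligomerise.
- An ortho MOM oxygen may capture it, with loss of the acetal.
- It may fragment at the C5–C6 bond (Grob-type retro-Michael), which erodes the enantiomeric purity set in step 7.
- Closure onto the crowded quaternary C4 may be too slow.

The fallback uses known chemistry: the Claisen rearrangement of 2-alkenyl-3,4-dihydro-2H-pyrans to cyclohex-3-enyl ketones. It sets out from 16 and returns at 20. The ester is removed first with TBAF, giving the δ-hydroxy ketone F1. Its cyclic hemiketal is dehydrated (PPTS, 4 Å MS) to the 6-ArK-2-styryl-3,4-dihydro-2H-pyrans, which are separated into the (2R,4S)-dihydropyran F2 (styryl trans to ArR) and the (2S,4S)-epimer F3. F3 can be returned to the mixture by acid-induced re-equilibration at C2. Heating F2 (toluene, 110–140 °C, BHT) should trigger the concerted [3,3] shift through the only accessible boat transition state, with transfer of chirality from the C–O carbon to C3. This gives the all-cis ketone F4, and DBU then epimerises C4 to give 20.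

**Step 17.**
- Transmetalation and insertion may be sluggish with an ortho-alkoxy boronic acid on an electron-rich, 6-substituted chromone.
- Protodeboronation competes.
- Facial selectivity may be poor.

The fallback sets out from 20 and 22 and returns at 25. Bromide 22 is converted with Mg into the arylmagnesium bromide F5. This is added under CuBr·SMe2/TMSCl (THF, –78 → –30 °C) in a copper-mediated 1,4-addition to the chromone, giving the silyl enol ether F6. Mild hydrolysis gives 25 together with its (2R)-epimer F7. These are diastereomers and are separated by chromatography. F7 is recycled by DBU equilibration through the ring-opened chalcone. That chalcone can only reclose through the former O1, because O5 stays protected.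

**Step 18.**
- Loss of the eight acetals may be incomplete or uneven.
- Freshly released ortho-phenols may add to C1=C2 or to the prenyl double bond during the acidic phase of the hydrolysis.
- The configuration at C2 may be lost.

The fallback sets out from 25 and returns at 27. The MOM groups are exchanged directly for triethylsilyl groups (TESOTf, 2,2′-bipyridyl), giving the isolable, chromatographable octakis(triethylsilyl) ether F8. Acetal cleavage is thus finished while every phenol is still capped. The phenols are then released in a separate operation with buffered fluoride (Et3N·3HF or KHF2/MeOH, 0 °C).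

## Further compounds

F1 | step 13 | δ-hydroxy ketone, (S) at the ArR-bearing carbon, carbinol epimers | CC(C)=CCCC(O)(/C=C/c1c(OCOC)cc2occc(=O)c2c1OCOC)C[C@H](c1ccc(OCOC)cc1OCOC)CC(=O)c1ccc(OCOC)c(CC=C(C)C)c1OCOC
F2 | step 13 | (2R,4S)-6-ArK-4-ArR-2-(4-methylpent-3-enyl)-2-[(E)-2-Chr-ethenyl]-3,4-dihydro-2H-pyran | CC(C)=CCC[C@]1(/C=C/c2c(OCOC)cc3occc(=O)c3c2OCOC)C[C@H](c2ccc(OCOC)cc2OCOC)C=C(c2ccc(OCOC)c(CC=C(C)C)c2OCOC)O1
F3 | step 13 | (2S,4S)-epimer of F2 | CC(C)=CCC[C@@]1(/C=C/c2c(OCOC)cc3occc(=O)c3c2OCOC)C[C@H](c2ccc(OCOC)cc2OCOC)C=C(c2ccc(OCOC)c(CC=C(C)C)c2OCOC)O1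
F4 | step 13 | (3R,4S,5S)-all-cis ketone, C4 epimer of 20 | CC(C)=CCCC1=C[C@@H](c2c(OCOC)cc3occc(=O)c3c2OCOC)[C@@H](C(=O)c2ccc(OCOC)c(CC=C(C)C)c2OCOC)[C@@H](c2ccc(OCOC)cc2OCOC)C1
F5 | step 17 | 2,4-bis(methoxymethoxy)phenylmagnesium bromide | COCOc1ccc([Mg]Br)c(OCOC)c1
F6 | step 17 | 4-(trimethylsilyloxy)-2H-chromene (silyl enol ether, C2 epimers) | CC(C)=CCCC1=C[C@@H](c2c(OCOC)cc3c(c2OCOC)C(O[Si](C)(C)C)=CC(c2ccc(OCOC)cc2OCOC)O3)[C@H](C(=O)c2ccc(OCOC)c(CC=C(C)C)c2OCOC)[C@@H](c2ccc(OCOC)cc2OCOC)C1
F7 | step 17 | (2R)-epimer of 25 | CC(C)=CCCC1=C[C@@H](c2c(OCOC)cc3c(c2OCOC)C(=O)C[C@H](c2ccc(OCOC)cc2OCOC)O3)[C@H](C(=O)c2ccc(OCOC)c(CC=C(C)C)c2OCOC)[C@@H](c2ccc(OCOC)cc2OCOC)C1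
F8 | step 18 | octakis(triethylsilyl) ether of the target | CC(C)=CCCC1=C[C@@H](c2c(O[Si](CC)(CC)CC)cc3c(c2O[Si](CC)(CC)CC)C(=O)C[C@@H](c2ccc(O[Si](CC)(CC)CC)cc2O[Si](CC)(CC)CC)O3)[C@H](C(=O)c2ccc(O[Si](CC)(CC)CC)c(CC=C(C)C)c2O[Si](CC)(CC)CC)[C@@H](c2ccc(O[Si](CC)(CC)CC)cc2O[Si](CC)(CC)CC)C1
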